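Late in a run of this kind I ask where the reagent has gone, and I compare two flasks that differ in one charge of reagent, 2.00 equiv against 0.800 equiv.

    solid substrate ⇌ dissolved substrate, rate k1*(cs1 - [dissolved substrate]) while solid is left; crystals form when [dissolved substrate] > cs1 (cs1 = 0.31 M, k1 = 2.2 × 10⁻⁴ s⁻¹)
    dissolved substrate + reagent → target (k2 = 1.4 × 10⁻⁴ M⁻¹ s⁻¹)
    reagent → side product (k3 = 5.4 × 10⁻⁵ s⁻¹)
    solid substrate + protic impurity → quenched substrate (k4 = 0.013 M⁻¹ s⁻¹)
    crystals ⇌ target, rate k5*(cs5 - [target]) while solid is left; crystals form when [target] > cs5 (cs5 = 10 mM, k5 = 0.021 s⁻¹)

solid substrate 1.0 M; reagent 2.00 equiv; protic impurity 0.0500 M; time 4.0 h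

* the target and crystals together standing at 4.0 h, as a percentage of the solid substrate charged
* concentration of dissolved substrate in solution at 4.0 h, in percent of saturation

- amounts and yields of target count crystals too
- given per volume of solution although it is solid: solid substrate, crystals
- at the start none of the solid substrate is in solution
- dissolved substrate means what is dissolved; the solid is not counted in it
- run time (flask): 4.0 h

Reagent has two exits: it makes target with dissolved substrate, or it decays to side product. Both rates carry [reagent], so their ratio depends on [dissolved substrate] and on the two rate constants. I carry the break-even concentration, the [dissolved substrate] at which both exits take equal reagent, the decay constant over the coupling constant: 0.386 M.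

[dissolved substrate] climbs from zero towards 0.31 M, which lies below break-even, so in both flasks more reagent leaves as side product than as target. The target's share of spent reagent stays under 44.6%. With [dissolved substrate] held at solubility, the upper case, the two exits together take 75.4% of the charged reagent by 4.0 h, the same fraction in either flask. Target therefore stays under 67.2% of the solid substrate charged in the recipe flask and under 26.9% in the neighbour, and these ceilings stand as the reagent charges do. Because the neighbour has less reagent draining its solution, I expect it to come closer to its ceiling. My hand stops there, with no figure for saturation.

The forecast says 33% and 64%, reasoning “so solid remains throughout”, and its yield sits under my ceiling.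

The simulation gives 33.0% and 64.1%, so the recipe flask at 4.00 h stands where the forecast put it, with 42.1% of the charge still solid. Its 0.982 M of side product against 0.330 M of target, turned through break-even, means reagent met a [reagent]-weighted mean [dissolved substrate] of 0.130 M, lower than solubility. The neighbour's 0.384 M against 0.160 M gives 0.161 M, higher. At 4.00 h that neighbour yields 16.0%, under its ceiling of 26.9%.

Its constants are assumed.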